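**Strategy.** Everything rests on disconnecting the C7–C11 bond of the lactone ring (O–C12–C11–C7–C8). The feature exploited is the contiguous triad C6–O, C7–C11, C8–O on the ten-membered ring, which is the footprint of a trans C6–C7 epoxide beside an acylated C8 oxygen. In one operation the anion of a C8-bound diethylphosphonoacetate opens the epoxide at C7 with inversion: it closes the cis-fused γ-lactone, sets C7, frees the C6 hydroxyl and leaves the phosphonate for the C13 methylenation. The precursor is the (6R,7S,8S)-6,7-epoxycyclodecyl phosphonoacetate 20, with C1 carried as a silyl-protected carbinol (oxidised last, so C10 is never α to a carbonyl under base or acid) and C4 as a triethylsilyl ether.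

Key step: step 16

Remark: skeleton locants are used throughout (C1 = ring carbon that ends as the ketone, C2 and C3 methylenes, C4 methyl carbinol, C5, C6 acyloxy carbon, C7, C8 lactone-oxygen carbon, C9, C10 methyl-bearing carbon, C11 and C12 lactone carbons, C13 exo-methylene); the target is addressed as the open C1-ketone/C4-hydroxyl form drawn, with which any transannular hemiketal would be in equilibrium.

**Step 1**
Reactants: 1 geraniol
Product: 2 (2S,3S)-2,3-epoxygeraniol
Conditions: Ti(OiPr)4 (5 mol %), L-(+)-diethyl tartrate (7 mol %), t-BuOOH, 4 Å molecular sieves, CH2Cl2, −20 °C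
Reagents that add atoms: tert-butyl hydroperoxide, CC(C)(C)OO
Why: Sharpless asymmetric epoxidation, in which the L-(+)-tartrate complex delivers oxygen to the face of the allylic alcohol that gives the 2S,3S epoxide and thereby fixes the future C4 carbinol centre.

**Step 2**
Reactants: 2 (2S,3S)-2,3-epoxygeraniol
Product: 3 (3S)-3,7-dimethyloct-6-ene-1,3-diol
Conditions: NaAlH2(OCH2CH2OMe)2 (Red-Al), THF, 0 °C→rt
Reagents that add atoms: none
Why: Directed hydride opening of a 2,3-epoxy alcohol, in which the aluminate bound to the primary oxygen delivers hydride to the adjacent epoxide carbon, giving the 1,3-diol and leaving the tertiary C–O bond (future C4) untouched.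

**Step 3**
Reactants: 3 (3S)-3,7-dimethyloct-6-ene-1,3-diol
Product: 4 (3S)-3,7-dimethyl-1,3-bis(triethylsilyloxy)oct-6-ene
Conditions: Et3SiOTf (2.5 equiv), 2,6-lutidine, CH2Cl2, −78→0 °C
Reagents that add atoms: triethylsilyl triflate, CC[Si](CC)(CC)OS(=O)(=O)C(F)(F)F
Why: Silyl ether formation, the triflate silylating the primary and the hindered tertiary hydroxyl alike, which protects C4–OH for the whole route and sets up the primary ether for direct oxidation.

**Step 4**
Reactants: 4 (3S)-3,7-dimethyl-1,3-bis(triethylsilyloxy)oct-6-ene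
Product: 5 (3S)-3,7-dimethyl-3-(triethylsilyloxy)oct-6-enal
Conditions: (COCl)2, DMSO, CH2Cl2, −78→−30 °C; Et3N, −78 °C→rt
Reagents that add atoms: none
Why: Swern oxidation, in which activated DMSO cleaves the primary triethylsilyl ether and oxidises it to the aldehyde (future C6) in the same flask while the hindered tertiary silyl ether does not react.

**Step 5**
Reactants: 5 (3S)-3,7-dimethyl-3-(triethylsilyloxy)oct-6-enal
Product: 6 (1E,4S)-1-iodo-4,8-dimethyl-4-(triethylsilyloxy)nona-1,7-diene
Conditions: CrCl2, CHI3, THF–dioxane (1:6), 0 °C→rt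
Reagents that add atoms: iodoform, IC(I)I
Why: Takai olefination, in which the geminal dichromium reagent formed from CHI3 and CrCl2 adds to the aldehyde and eliminates to give the (E)-iodoalkene, supplying C7.

**Step 6**
Reactants: 6 (1E,4S)-1-iodo-4,8-dimethyl-4-(triethylsilyloxy)nona-1,7-diene
Product: 8 (4S,6E)-7-iodo-4-methyl-4-(triethylsilyloxy)hept-6-enal, via vicinal diol 7 (not isolated)
Conditions: OsO4 (2 mol %), NaIO4, 2,6-lutidine, dioxane–H2O (3:1), rt
Reagents that add atoms: osmium tetroxide, O=[Os](=O)(=O)=O (oxygen, turned over by sodium periodate, [Na+].[O-]I(=O)(=O)=O)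
Why: Lemieux–Johnson oxidative cleavage, in which OsO4 dihydroxylates the electron-rich trisubstituted alkene much faster than the electron-poor iodoalkene and periodate cleaves the diol, unveiling C1 as the aldehyde.

**Step 7**
Reactants: 8 (4S,6E)-7-iodo-4-methyl-4-(triethylsilyloxy)hept-6-enal
Product: 10 (1E,4S,7R,8R)-1-iodo-4,8-dimethyl-4-(triethylsilyloxy)deca-1,9-dien-7-ol, via diisopinocampheylborinate 9 (not isolated)
Conditions: (Z)-but-2-ene, KOt-Bu, n-BuLi, THF, −78→−45 °C; (−)-Ipc2BOMe, −78 °C; BF3·OEt2; 8, −78 °C; then NaOH, H2O2, rt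
Reagents that add atoms: (Z)-but-2-ene, C/C=C\C (boron and the isopinocampheyl groups of (−)-Ipc2BOMe, COB([C@@H]1C[C@@H]2C[C@H]([C@H]1C)C2(C)C)[C@@H]1C[C@@H]2C[C@H]([C@H]1C)C2(C)C, stay only in 9)
Why: Brown crotylboration, in which the (Z)-crotylborane adds through a chair six-membered transition state to give the syn adduct and the isopinocampheyl groups derived from (+)-α-pinene direct attack to the si face of the aldehyde, setting C10 as R (the C1 carbinol, also R, is oxidised at the end).

**Step 8**
Reactants: 10 (1E,4S,7R,8R)-1-iodo-4,8-dimethyl-4-(triethylsilyloxy)deca-1,9-dien-7-ol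
Product: 11 (1E,4S,7R,8R)-7-(tert-butyldimethylsilyloxy)-1-iodo-4,8-dimethyl-4-(triethylsilyloxy)deca-1,9-diene
Conditions: t-BuMe2SiOTf, 2,6-lutidine, CH2Cl2, −78→0 °C
Reagents that add atoms: tert-butyldimethylsilyl triflate, CC(C)(C)[Si](C)(C)OS(=O)(=O)C(F)(F)F
Why: Silyl ether formation, masking the C1 carbinol as a robust TBS ether so that C1 stays sp3 until the last step.

**Step 9**
Reactants: 11 (1E,4S,7R,8R)-7-(tert-butyldimethylsilyloxy)-1-iodo-4,8-dimethyl-4-(triethylsilyloxy)deca-1,9-diene
Product: 13 (3R,4R,7S,9E)-4-(tert-butyldimethylsilyloxy)-10-iodo-3,7-dimethyl-7-(triethylsilyloxy)dec-9-en-1-ol, via B-alkyl-9-BBN borane 12 (not isolated)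
Conditions: 9-BBN, THF, 0 °C→rt; NaOH, H2O2, 0 °C
Reagents that add atoms: hydrogen peroxide, OO (boron of 9-BBN, B1C2CCCC1CCC2, stays only in 12)
Why: Hydroboration–oxidation, in which 9-BBN adds anti-Markovnikov to the monosubstituted alkene (boron at C8) far faster than to the deactivated iodoalkene and oxidation gives the C8 primary alcohol.

**Step 10**
Reactants: 13 (3R,4R,7S,9E)-4-(tert-butyldimethylsilyloxy)-10-iodo-3,7-dimethyl-7-(triethylsilyloxy)dec-9-en-1-ol
Product: 14 (3R,4R,7S,9E)-4-(tert-butyldimethylsilyloxy)-10-iodo-3,7-dimethyl-7-(triethylsilyloxy)dec-9-enal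
Conditions: Dess–Martin periodinane, pyridine, CH2Cl2, 0 °C→rt
Reagents that add atoms: none
Why: Dess–Martin oxidation of the primary alcohol under buffered conditions that leave the silyl ethers and the iodoalkene intact, C10 being β and not α to the new C8 aldehyde.

**Step 11**
Reactants: 14 (3R,4R,7S,9E)-4-(tert-butyldimethylsilyloxy)-10-iodo-3,7-dimethyl-7-(triethylsilyloxy)dec-9-enal
Product: 15 (1R,4S,10R,6E)-1-(tert-butyldimethylsilyloxy)-4,10-dimethyl-4-(triethylsilyloxy)cyclodec-6-en-8-ol (both C8 epimers)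
Conditions: CrCl2 (10 equiv), NiCl2 (cat.), DMSO–THF, rt, slow addition to 0.003 M
Reagents that add atoms: none
Why: Nozaki–Hiyama–Kishi reaction, in which NiCl2-catalysed activation of the C7–I bond and transfer to chromium give an (E)-alkenylchromium reagent that adds only to the C8 aldehyde, high dilution favouring the ten-membered ring with the E geometry retained; the C8 configuration is left open because steps 12 and 13 reset it.

**Step 12**
Reactants: 15 (1R,4S,10R,6E)-1-(tert-butyldimethylsilyloxy)-4,10-dimethyl-4-(triethylsilyloxy)cyclodec-6-en-8-ol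
Product: 16 (1R,4S,10R,6E)-1-(tert-butyldimethylsilyloxy)-4,10-dimethyl-4-(triethylsilyloxy)cyclodec-6-en-8-one
Conditions: Dess–Martin periodinane, pyridine, CH2Cl2, 0 °C→rt
Reagents that add atoms: none
Why: Dess–Martin oxidation of an allylic alcohol, by which both C8 epimers converge on one (E)-enone.

**Step 13**
Reactants: 16 (1R,4S,10R,6E)-1-(tert-butyldimethylsilyloxy)-4,10-dimethyl-4-(triethylsilyloxy)cyclodec-6-en-8-one
Product: 17 (1R,4S,8R,10R,6E)-1-(tert-butyldimethylsilyloxy)-4,10-dimethyl-4-(triethylsilyloxy)cyclodec-6-en-8-ol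
Conditions: (S)-2-methyl-CBS-oxazaborolidine, catecholborane, toluene, −78 °C
Reagents that add atoms: none
Why: Corey–Bakshi–Shibata reduction, in which the (S)-oxazaborolidine binds the ketone with the alkenyl arm as the large group and delivers hydride to give the 8R allylic alcohol under reagent control, the low temperature with catecholborane avoiding alkene hydroboration.

**Step 14**
Reactants: 17 (1R,4S,8R,10R,6E)-1-(tert-butyldimethylsilyloxy)-4,10-dimethyl-4-(triethylsilyloxy)cyclodec-6-en-8-ol
Product: 18 (1R,4S,6R,7R,8R,10R)-1-(tert-butyldimethylsilyloxy)-6,7-epoxy-4,10-dimethyl-4-(triethylsilyloxy)cyclodecan-8-ol (trans epoxide, anti to the C8 hydroxyl)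
Conditions: Ti(OiPr)4 (0.3 equiv), D-(−)-diisopropyl tartrate (0.36 equiv), t-BuOOH, 4 Å molecular sieves, CH2Cl2, −20 °C
Reagents that add atoms: tert-butyl hydroperoxide, CC(C)(C)OO
Why: Sharpless asymmetric epoxidation of a secondary allylic alcohol, in which the 8R carbinol and D-(−)-tartrate form the matched pair and oxygen is delivered to the C6–C7 face that gives the trans epoxide anti (erythro) to the C8 hydroxyl.

**Step 15**
Reactants: 18 (1R,4S,6R,7R,8R,10R)-1-(tert-butyldimethylsilyloxy)-6,7-epoxy-4,10-dimethyl-4-(triethylsilyloxy)cyclodecan-8-ol; 19 diethylphosphonoacetic acid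
Product: 20 (1R,4S,6R,7S,8S,10R)-1-(tert-butyldimethylsilyloxy)-6,7-epoxy-4,10-dimethyl-4-(triethylsilyloxy)cyclodecan-8-yl 2-(diethoxyphosphoryl)acetate
Conditions: PPh3, diisopropyl azodicarboxylate, toluene, 0 °C→rt
Reagents that add atoms: none
Why: Mitsunobu esterification, in which the carboxylate of 19 displaces the phosphonium-activated C8 oxygen by SN2 and so inverts C8 to S, turning the anti into the syn epoxy ester needed for a cis ring fusion while the epoxide is untouched under these neutral conditions.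

**Step 16**
Reactants: 20 (1R,4S,6R,7S,8S,10R)-1-(tert-butyldimethylsilyloxy)-6,7-epoxy-4,10-dimethyl-4-(triethylsilyloxy)cyclodecan-8-yl 2-(diethoxyphosphoryl)acetate
Product: 21 (1R,4S,6R,7R,8S,10R,11S)-cis-fused 12,8-lactone bearing 11-(diethoxyphosphoryl), free 6-hydroxyl, 1-(tert-butyldimethylsilyloxy), 4-(triethylsilyloxy) and 4,10-dimethyl groups
Conditions: NaH (1.1 equiv), THF, 0→45 °C; AcOH quench at 0 °C
Reagents that add atoms: none
Why: NaH forms the phosphonate-stabilised ester anion, whose carbon C11 attacks C7 from the side opposite the C7–O bond of the epoxide (intramolecular SN2), forming C7–C11 and releasing the C6 alkoxide, which is protonated at once by the acidic C11–H so that the product rests as its stabilised lactone enolate until the acetic acid quench. The closest known reaction type is the ring-forming opening of an epoxide by a tethered stabilised carbanion, here in its lactone-forming variant, which parallels the tethered conjugate addition of phosphonoacetate esters that gives α-phosphono-γ-lactones. The lactone ring O–C12–C11–C7–C8 closes in the 5-exo-tet mode. C7 is set by inversion, so the trans epoxide translates into the anti C6–O/C7–C11 relationship, and with the 8S ester oxygen this inversion can only give the cis ring fusion; C11 is epimerisable and should settle trans to the C6 branch. The step needs attack at C7 and not at C6, and the three-atom O–C12–C11 tether secures this, since only the proximal carbon lies on a near-collinear trajectory whereas the six-membered endo mode at C6 is geometrically poor. Moderate temperature and one equivalent of base should hold back phosphoryl transfer to the C6 oxygen and lactone migration to O6.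

**Step 17**
Reactants: 21 cis-fused 11-phosphono 12,8-lactone with free C6 hydroxyl
Product: 22 (1R,4S,6R,7S,8S,10R,11S)-6-O-isobutyryl derivative of 21
Conditions: (i-PrCO)2O, pyridine, 4-(dimethylamino)pyridine (cat.), CH2Cl2, 0 °C→rt
Reagents that add atoms: isobutyric anhydride, CC(C)C(=O)OC(=O)C(C)C
Why: Nucleophile-catalysed acylation (esterification) of the secondary C6 hydroxyl in a weakly basic medium that leaves the acidic C11–H and both silyl ethers alone.

**Step 18**
Reactants: 22 6-O-isobutyryl 11-phosphono 12,8-lactone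
Product: 23 (1R,4S,6R,7S,8S,10R)-11(13)-methylene 12,8-lactone with 6-isobutyryloxy, 1-(tert-butyldimethylsilyloxy) and 4-(triethylsilyloxy) groups
Conditions: aq. HCHO (37 %), K2CO3, THF, 0 °C→rt
Reagents that add atoms: formaldehyde, C=O
Why: Horner–Wadsworth–Emmons olefination, in which the carbonate-generated phosphonate anion adds to formaldehyde and loses diethyl phosphate to install the C11=C13 methylene, erasing the C11 centre.

**Step 19**
Reactants: 23 bis-silylated 11(13)-methylene 12,8-lactone
Product: 24 (1R,4S,6R,7S,8S,10R)-1,4-dihydroxy-6-isobutyryloxy-11(13)-methylene 12,8-lactone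
Conditions: HF·pyridine, pyridine, THF, 0 °C→rt
Reagents that add atoms: none
Why: Fluoride-mediated desilylation, buffered HF cleaving the secondary TBS and the tertiary triethylsilyl ether without touching the methylene lactone or the isobutyrate.

**Step 20**
Reactants: 24 1,4-dihydroxy-6-isobutyryloxy-11(13)-methylene 12,8-lactone
Product: 25 target, (4S,6R,7S,8S,10R)-4-hydroxy-6-isobutyryloxy-1-oxo-11(13)-methylene 12,8-lactone (CNP0293926.1)
Conditions: Dess–Martin periodinane, pyridine, CH2Cl2, 0 °C→rt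
Reagents that add atoms: none
Why: Dess–Martin oxidation, in which only the secondary C1 carbinol can be oxidised (C4–OH is tertiary) and the buffered neutral conditions should leave the newly α-positioned C10 centre unepimerised.

**Compound list**
1 | geraniol, (2E)-3,7-dimethylocta-2,6-dien-1-ol | CC(C)=CCC/C(C)=C/CO | starting material
2 | (2S,3S)-2,3-epoxygeraniol | CC(C)=CCC[C@]1(C)O[C@H]1CO | intermediate
3 | (3S)-3,7-dimethyloct-6-ene-1,3-diol | CC(C)=CCC[C@](C)(O)CCO | intermediate
4 | (3S)-3,7-dimethyl-1,3-bis(triethylsilyloxy)oct-6-ene | CC(C)=CCC[C@](C)(O[Si](CC)(CC)CC)CCO[Si](CC)(CC)CC | intermediate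
5 | (3S)-3,7-dimethyl-3-(triethylsilyloxy)oct-6-enal | CC(C)=CCC[C@](C)(O[Si](CC)(CC)CC)CC=O | intermediate
6 | (1E,4S)-1-iodo-4,8-dimethyl-4-(triethylsilyloxy)nona-1,7-diene | CC(C)=CCC[C@](C)(O[Si](CC)(CC)CC)C/C=C/I | intermediate
7 | (6S,8E)-9-iodo-2,6-dimethyl-6-(triethylsilyloxy)non-8-ene-2,3-diol (C3 epimers) | CC(C)(O)C(O)CC[C@](C)(O[Si](CC)(CC)CC)C/C=C/I | intermediate (not isolated)
8 | (4S,6E)-7-iodo-4-methyl-4-(triethylsilyloxy)hept-6-enal | O=CCC[C@](C)(O[Si](CC)(CC)CC)C/C=C/I | intermediate
9 | bis(isopinocampheyl)borinate of 10 | C=C[C@@H](C)[C@H](OB([C@@H]1C[C@@H]2C[C@H]([C@H]1C)C2(C)C)[C@@H]1C[C@@H]2C[C@H]([C@H]1C)C2(C)C)CC[C@](C)(O[Si](CC)(CC)CC)C/C=C/I | intermediate (not isolated)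
10 | (1E,4S,7R,8R)-1-iodo-4,8-dimethyl-4-(triethylsilyloxy)deca-1,9-dien-7-ol | C=C[C@@H](C)[C@H](O)CC[C@](C)(O[Si](CC)(CC)CC)C/C=C/I | intermediate
11 | (1E,4S,7R,8R)-7-(tert-butyldimethylsilyloxy)-1-iodo-4,8-dimethyl-4-(triethylsilyloxy)deca-1,9-diene | C=C[C@@H](C)[C@H](O[Si](C)(C)C(C)(C)C)CC[C@](C)(O[Si](CC)(CC)CC)C/C=C/I | intermediate
12 | B-alkyl-9-BBN borane of 11 (boron on C8) | B1(C2CCCC1CCC2)CC[C@@H](C)[C@H](O[Si](C)(C)C(C)(C)C)CC[C@](C)(O[Si](CC)(CC)CC)C/C=C/I | intermediate (not isolated)
13 | (3R,4R,7S,9E)-4-(tert-butyldimethylsilyloxy)-10-iodo-3,7-dimethyl-7-(triethylsilyloxy)dec-9-en-1-ol | OCC[C@@H](C)[C@H](O[Si](C)(C)C(C)(C)C)CC[C@](C)(O[Si](CC)(CC)CC)C/C=C/I | intermediate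
14 | (3R,4R,7S,9E)-4-(tert-butyldimethylsilyloxy)-10-iodo-3,7-dimethyl-7-(triethylsilyloxy)dec-9-enal | O=CC[C@@H](C)[C@H](O[Si](C)(C)C(C)(C)C)CC[C@](C)(O[Si](CC)(CC)CC)C/C=C/I | intermediate
15 | (1R,4S,10R,6E)-1-(tert-butyldimethylsilyloxy)-4,10-dimethyl-4-(triethylsilyloxy)cyclodec-6-en-8-ol, C8 epimers | OC1C[C@@H](C)[C@H](O[Si](C)(C)C(C)(C)C)CC[C@](C)(O[Si](CC)(CC)CC)C/C=C/1 | intermediate
16 | (1R,4S,10R,6E)-1-(tert-butyldimethylsilyloxy)-4,10-dimethyl-4-(triethylsilyloxy)cyclodec-6-en-8-one | O=C1C[C@@H](C)[C@H](O[Si](C)(C)C(C)(C)C)CC[C@](C)(O[Si](CC)(CC)CC)C/C=C/1 | intermediate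
17 | (1R,4S,8R,10R,6E)-1-(tert-butyldimethylsilyloxy)-4,10-dimethyl-4-(triethylsilyloxy)cyclodec-6-en-8-ol | O[C@@H]1C[C@@H](C)[C@H](O[Si](C)(C)C(C)(C)C)CC[C@](C)(O[Si](CC)(CC)CC)C/C=C/1 | intermediate
18 | (1R,4S,6R,7R,8R,10R)-1-(tert-butyldimethylsilyloxy)-6,7-epoxy-4,10-dimethyl-4-(triethylsilyloxy)cyclodecan-8-ol | O[C@@H]1C[C@@H](C)[C@H](O[Si](C)(C)C(C)(C)C)CC[C@](C)(O[Si](CC)(CC)CC)C[C@H]2O[C@H]12 | intermediate
19 | diethylphosphonoacetic acid, 2-(diethoxyphosphoryl)acetic acid | CCOP(=O)(CC(=O)O)OCC | starting material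
20 | (1R,4S,6R,7S,8S,10R)-1-(tert-butyldimethylsilyloxy)-6,7-epoxy-4,10-dimethyl-4-(triethylsilyloxy)cyclodecan-8-yl 2-(diethoxyphosphoryl)acetate | CCOP(=O)(OCC)CC(=O)O[C@H]1C[C@@H](C)[C@H](O[Si](C)(C)C(C)(C)C)CC[C@](C)(O[Si](CC)(CC)CC)C[C@H]2O[C@H]12 | intermediate (key-step precursor)
21 | (1R,4S,6R,7R,8S,10R,11S)-cis-fused 11-(diethoxyphosphoryl) 12,8-lactone, C6–OH free, C1–OTBS, C4–OSiEt3 | CCOP(=O)(OCC)[C@@H]1C(=O)O[C@H]2C[C@@H](C)[C@H](O[Si](C)(C)C(C)(C)C)CC[C@](C)(O[Si](CC)(CC)CC)C[C@@H](O)[C@@H]12 | intermediate (key-step product)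
22 | (1R,4S,6R,7S,8S,10R,11S)-6-O-isobutyryl derivative of 21 | CCOP(=O)(OCC)[C@@H]1C(=O)O[C@H]2C[C@@H](C)[C@H](O[Si](C)(C)C(C)(C)C)CC[C@](C)(O[Si](CC)(CC)CC)C[C@@H](OC(=O)C(C)C)[C@@H]12 | intermediate
23 | (1R,4S,6R,7S,8S,10R)-11(13)-methylene 12,8-lactone, 6-isobutyryloxy, C1–OTBS, C4–OSiEt3 | C=C1C(=O)O[C@H]2C[C@@H](C)[C@H](O[Si](C)(C)C(C)(C)C)CC[C@](C)(O[Si](CC)(CC)CC)C[C@@H](OC(=O)C(C)C)[C@@H]12 | intermediate
24 | (1R,4S,6R,7S,8S,10R)-1,4-dihydroxy-6-isobutyryloxy-11(13)-methylene 12,8-lactone | C=C1C(=O)O[C@H]2C[C@@H](C)[C@H](O)CC[C@](C)(O)C[C@@H](OC(=O)C(C)C)[C@@H]12 | intermediate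
25 | (4S,6R,7S,8S,10R)-4-hydroxy-6-isobutyryloxy-1-oxo-11(13)-methylene 12,8-lactone (CNP0293926.1) | C=C1C(=O)O[C@H]2C[C@@H](C)C(=O)CC[C@](C)(O)C[C@@H](OC(=O)C(C)C)[C@@H]12 | target

**Step count.** Total: 20 steps, all in one line from geraniol; longest linear sequence: 20 steps.

**Steps most likely to fail**

1. Step 16 (lactone annulation). The enolate unit lies inside the ring being formed, so the ester-linked anion may be slow to reach the backside of C7. Competing processes are opening at C6, transfer of the phosphoryl group to the freed C6 oxygen followed by cyclopropane closure, and lactone migration to O6.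
Fallback (sets out from 16, returns at 22): reduction of enone 16 with the (R)-oxazaborolidine and catecholborane should give the 8S allylic alcohol F1. Carbodiimide esterification with 19 (retention) gives the allylic phosphonoacetate F2, and Regitz diazo transfer (p-acetamidobenzenesulfonyl azide, DBU) gives the α-diazo phosphonoacetate F3. Rh2(OAc)4-catalysed intramolecular cyclopropanation of the C6=C7 bond then gives the cyclopropane-fused α-phosphono lactone F4, in which C11 is bonded to both C7 and C6 and the lactone is already cis-fused. Homoconjugate opening of this doubly activated cyclopropane at C6 by caesium isobutyrate (isobutyric acid, DMSO, heat) proceeds with inversion at C6 and gives 22 directly, with the same anti C6–O/C7–C11 relationship.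

2. Step 11 (ten-membered ring closure). Intermolecular coupling and simple reduction of the C–I bond may outrun closure of the strained ring even at high dilution.
Fallback (sets out from 11, returns at 15): borane 12, made as in step 9, is not oxidised but submitted to an intramolecular B-alkyl Suzuki–Miyaura coupling (Pd(dppf)Cl2, AsPh3, Cs2CO3, DMF–THF–H2O, high dilution). This joins C8 to C7 and gives the (E)-cyclodecene F5 with C8 as a methylene. Allylic hydroxylation (SeO2, t-BuOOH, CH2Cl2) is expected at the unhindered C8 methylene and not at the neopentyl C5, and gives 15.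

3. Step 15 (inversion at C8). SN2 displacement at a ring carbinol flanked by the epoxide may be slow, letting elimination or acyl transfer with retention compete.
Fallback (sets out from 16, returns at 20): the 8S allylic alcohol F1 (made from 16 as in the first fallback) is epoxidised under reagent control by Shi epoxidation (D-fructose-derived ketone, KHSO5, buffered MeCN–dimethoxymethane–H2O, 0 °C), which should give the syn epoxy alcohol F6. Carbodiimide esterification with 19 (DCC, 4-(dimethylamino)pyridine, CH2Cl2) proceeds with retention and gives 20 without any inversion step.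

**Further compounds**
F1 | step 16 | (1R,4S,8S,10R,6E)-1-(tert-butyldimethylsilyloxy)-4,10-dimethyl-4-(triethylsilyloxy)cyclodec-6-en-8-ol | O[C@H]1C[C@@H](C)[C@H](O[Si](C)(C)C(C)(C)C)CC[C@](C)(O[Si](CC)(CC)CC)C/C=C/1
F2 | step 16 | 8-O-[2-(diethoxyphosphoryl)acetyl] ester of F1 | CCOP(=O)(OCC)CC(=O)O[C@H]1C[C@@H](C)[C@H](O[Si](C)(C)C(C)(C)C)CC[C@](C)(O[Si](CC)(CC)CC)C/C=C/1
F3 | step 16 | 8-O-[2-diazo-2-(diethoxyphosphoryl)acetyl] ester of F1 | CCOP(=O)(OCC)C(=[N+]=[N-])C(=O)O[C@H]1C[C@@H](C)[C@H](O[Si](C)(C)C(C)(C)C)CC[C@](C)(O[Si](CC)(CC)CC)C/C=C/1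
F4 | step 16 | cyclopropane-fused 11-(diethoxyphosphoryl) 12,8-lactone (C11 bonded to C6 and C7) | CCOP(=O)(OCC)[C@@]12C(=O)O[C@H]3C[C@@H](C)[C@H](O[Si](C)(C)C(C)(C)C)CC[C@](C)(O[Si](CC)(CC)CC)C[C@H]1[C@@H]23
F5 | step 11 | (1R,4S,10R,6E)-1-(tert-butyldimethylsilyloxy)-4,10-dimethyl-4-(triethylsilyloxy)cyclodec-6-ene | C1C[C@@H](C)[C@H](O[Si](C)(C)C(C)(C)C)CC[C@](C)(O[Si](CC)(CC)CC)C/C=C/1
F6 | step 15 | (1R,4S,6R,7R,8S,10R)-1-(tert-butyldimethylsilyloxy)-6,7-epoxy-4,10-dimethyl-4-(triethylsilyloxy)cyclodecan-8-ol (epoxide syn to the C8 hydroxyl) | O[C@H]1C[C@@H](C)[C@H](O[Si](C)(C)C(C)(C)C)CC[C@](C)(O[Si](CC)(CC)CC)C[C@H]2O[C@H]12
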